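**Retrosynthetic overview**

1. The two phenols of target 21 are unmasked last from dibenzyl ether 20, and the C4 ketone is made late from the C4 methylene of flavan ester 17 (DDQ/water, then periodinane).
2. The C2–phenyl bond (ring B) is cut next: ZnPh2 on the anomeric bromide made from acetate 13, with the C3 hexanoate steering phenyl trans through a dioxolenium ion.
3. Ring C comes from one formal [4+2] that forms C3–C4 and O1–C2. The feature used: C4 is carried by C4a, ortho to the O1-bearing C8a of electron-rich ring A, so C4–C4a–C8a–O1 is a latent ortho-quinone methide, and C3 with its ester oxygen is the alpha carbon of an aldehyde whose carbonyl carbon becomes C2.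
4. Precursors: sulfone 5 from 2,4,6-trihydroxybenzaldehyde in three steps, and 2-oxoethyl hexanoate 8 from allyl hexanoate by ozonolysis.
5. Ring order: ring A is bought, ring C is closed in step 5, ring B is attached in step 7.

Key step: step 5

Remark: locants O1, C2, C3, C4, C4a, C5 to C8 and C8a are those of the chroman core; ring A is the benzo ring, ring C the oxygen ring, ring B the C2 phenyl.

Assumption: the sense of induction is taken from the usual shielding model for E-enamines of diarylprolinol silyl ethers, on which the (R)-catalyst gives the required C3 configuration; if the alpha-acyloxy enamine reacts with the opposite sense, the (S)-catalyst is used instead.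

**Route**

Step 1
Reactants: 1 2,4,6-trihydroxybenzaldehyde; 2 benzyl bromide
Product: 3 2,4-bis(benzyloxy)-6-hydroxybenzaldehyde
Conditions: 2 (2.05 equiv), K2CO3 (2.2 equiv), DMF, 0 °C to rt
Reagents that add atoms: none
Why: Williamson ether synthesis in which the para hydroxyl and one ortho hydroxyl are alkylated, while the remaining ortho hydroxyl is held in a hydrogen bond to the aldehyde carbonyl and is the least nucleophilic, so two equivalents of benzyl bromide should stop at the 2,4-dibenzyl ether.

Step 2
Reactants: 3 2,4-bis(benzyloxy)-6-hydroxybenzaldehyde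
Product: 4 3,5-bis(benzyloxy)-2-(hydroxymethyl)phenol
Conditions: NaBH4, THF/MeOH, 0 °C; pH 7 buffer work-up; used crude at once
Reagents that add atoms: none
Why: Borohydride reduction of the aldehyde to the 2-hydroxybenzyl alcohol at low temperature; the benzyl ethers are inert and the neutral work-up spares the acid-sensitive product.

Step 3
Reactants: 4 3,5-bis(benzyloxy)-2-(hydroxymethyl)phenol
Product: 5 3,5-bis(benzyloxy)-2-[(4-methylphenyl)sulfonylmethyl]phenol
Conditions: p-toluenesulfinic acid (3 equiv, freshly liberated from its sodium salt), CH2Cl2, 0 °C to rt, slow addition of 4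
Reagents that add atoms: p-toluenesulfinic acid, Cc1ccc(cc1)S(=O)O
Why: Acid-promoted substitution of the electron-rich 2-hydroxybenzyl alcohol through its benzylic cation or quinone methide, trapped at sulfur by the sulfinate (sulfinate S-alkylation, the usual preparation of 2-(sulfonylmethyl)phenols); the excess of sulfinic acid should outrun self-condensation on ring A.

Step 4
Reactants: 6 allyl hexanoate
Product: 8 2-oxoethyl hexanoate, via ozonide 7 (not isolated)
Conditions: O3, CH2Cl2, −78 °C; then Me2S, −78 °C to rt; used freshly prepared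
Reagents that add atoms: ozone, [O-][O+]=O
Why: Ozonolysis through the Criegee ozonide with reductive work-up cleaves the terminal alkene to the aldehyde and formaldehyde and leaves the ester untouched.

Step 5
Reactants: 5 3,5-bis(benzyloxy)-2-[(4-methylphenyl)sulfonylmethyl]phenol; 8 2-oxoethyl hexanoate
Product: 12 (3S)-5,7-bis(benzyloxy)-2-hydroxychroman-3-yl hexanoate as an anomeric mixture at C2, via ortho-quinone methide 9 (not isolated), via enamine 10 (not isolated), via open-chain phenol aldehyde 11 (not isolated)
Conditions: 8 (2.5 equiv), (R)-2-[diphenyl(trimethylsilyloxy)methyl]pyrrolidine (20 mol%), Na2CO3 (1.5 equiv), CH2Cl2, 0 °C to rt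
Reagents that add atoms: none
Why: Proposed new method: carbonate deprotonates the phenol of 5 and loss of sulfinate gives methide 9, while the amine condenses with 8 to the E-enamine 10, whose carbon C3 adds to the exocyclic methide carbon C4 and rearomatises ring A, after which hydrolysis of the iminium gives phenol aldehyde 11 and returns the catalyst. The closest known reaction type is the aminocatalytic formal [4+2] of alkyl aldehydes with aryl-substituted ortho-quinone methides released from 2-(sulfonylmethyl)phenols, which gives chroman-2-ols; new here are the alpha-acyloxy donor, whose enamine is less nucleophilic but meets a very electrophilic partner, and the unsubstituted methide carbon. Ring C closes by 6-exo-trig addition of the phenol oxygen O1 to the aldehyde carbon C2 (lactolisation), so the step forms C3–C4 and O1–C2. The stereocentre C3 is set by the catalyst, whose diphenyl(silyloxy)methyl group shields one face of the s-trans E-enamine so that the methide approaches the open face, which for the (R)-catalyst corresponds to the (3S)-lactol, while C2 remains an anomeric mixture that is reset in step 7. The step needs enantioselectivity at C3, bond formation only at C4 and suppression of methide self-condensation; the first rests on the catalyst, the second on the fact that the methide carbon is the only electrophilic site of 9, and the third on slow release of 9 by the insoluble base in the presence of excess 8. Lactol formation masks the aldehyde and so should protect C3 from epimerisation through renewed enamine formation.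

Step 6
Reactants: 12 (3S)-5,7-bis(benzyloxy)-2-hydroxychroman-3-yl hexanoate
Product: 13 (3S)-2-acetoxy-5,7-bis(benzyloxy)chroman-3-yl hexanoate as an anomeric mixture at C2
Conditions: Ac2O, pyridine, 4-(dimethylamino)pyridine (cat.), CH2Cl2, 0 °C
Reagents that add atoms: acetic anhydride, CC(=O)OC(C)=O
Why: Amine-catalysed acylation of the anomeric hydroxyl gives a stable acetate that can be purified and later serves as the leaving group at C2; C3 is not touched.

Step 7
Reactants: 13 (3S)-2-acetoxy-5,7-bis(benzyloxy)chroman-3-yl hexanoate; 14 diphenylzinc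
Product: 17 (2R,3S)-5,7-bis(benzyloxy)-2-phenylchroman-3-yl hexanoate, via anomeric bromide 15 (not isolated), via dioxolenium ion 16 (not isolated)
Conditions: Me3SiBr (1.5 equiv), CH2Cl2, 0 °C to rt, then evaporation; ZnPh2 (2 equiv), toluene/Bu2O, 0 to 60 °C
Reagents that add atoms: none
Why: Me3SiBr exchanges the anomeric acetate for bromide, ZnPh2 then abstracts the bromide as a Lewis acid so that the C3 hexanoate closes onto C2 to give the cis-fused dioxolenium ion 16, and phenyl passes from zinc to C2 on the face opposite the bridging acyloxy group, which sets C2 as R and trans to C3; this is the arylzinc substitution of 2-O-acyl glycosyl bromides with neighbouring-group participation that is used for 1,2-trans C-aryl glycosides, and esters and benzyl ethers are inert to the organozinc.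

Step 8
Reactants: 17 (2R,3S)-5,7-bis(benzyloxy)-2-phenylchroman-3-yl hexanoate
Product: 19 (2R,3S)-5,7-bis(benzyloxy)-4-hydroxy-2-phenylchroman-3-yl hexanoate as a mixture of C4 epimers, via C4 benzylic cation 18 (not isolated)
Conditions: DDQ (1.5 equiv), CH2Cl2/H2O, rt
Reagents that add atoms: water, O
Why: Benzylic oxidation by hydride abstraction with DDQ at C4, the only position whose cation is stabilised by the ortho and para oxygen donors of ring A, followed by capture of cation 18 by water, as is known for 5,7-dialkoxyflavan-3-ol derivatives; unsubstituted benzyl ethers resist DDQ, and the C4 configuration does not matter because the alcohol is oxidised in step 9.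

Step 9
Reactants: 19 (2R,3S)-5,7-bis(benzyloxy)-4-hydroxy-2-phenylchroman-3-yl hexanoate
Product: 20 (2R,3R)-5,7-bis(benzyloxy)-4-oxo-2-phenylchroman-3-yl hexanoate
Conditions: Dess–Martin periodinane, CH2Cl2, 0 °C to rt
Reagents that add atoms: none
Why: Dess–Martin oxidation of the benzylic secondary alcohol to the aryl ketone under non-basic conditions, which avoids enolisation at C3 and ring opening by beta-elimination of the phenoxide; C2 and C3 are untouched, and C3 is now named R only because C4 outranks C2.

Step 10
Reactants: 20 (2R,3R)-5,7-bis(benzyloxy)-4-oxo-2-phenylchroman-3-yl hexanoate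
Product: 21 (2R,3R)-5,7-dihydroxy-4-oxo-2-phenylchroman-3-yl hexanoate
Conditions: H2 (1 atm), Pd/C, EtOAc, rt, stopped at full conversion
Reagents that add atoms: none
Why: Catalytic hydrogenolysis of the two aryl benzyl ethers; the ester, the hydrogen-bonded aryl ketone and the C2–O1 bond should survive these mild conditions, and no stereocentre is touched.

**Compound list**

1 | 2,4,6-trihydroxybenzaldehyde | O=Cc1c(O)cc(O)cc1O | starting material
2 | benzyl bromide | BrCc1ccccc1 | starting material
3 | 2,4-bis(benzyloxy)-6-hydroxybenzaldehyde | O=Cc1c(O)cc(OCc2ccccc2)cc1OCc1ccccc1 | intermediate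
4 | 3,5-bis(benzyloxy)-2-(hydroxymethyl)phenol | OCc1c(O)cc(OCc2ccccc2)cc1OCc1ccccc1 | intermediate
5 | 3,5-bis(benzyloxy)-2-[(4-methylphenyl)sulfonylmethyl]phenol | Oc1cc(OCc2ccccc2)cc(OCc2ccccc2)c1CS(=O)(=O)c1ccc(C)cc1 | intermediate
6 | allyl hexanoate (prop-2-en-1-yl hexanoate) | C=CCOC(=O)CCCCC | starting material
7 | (1,2,4-trioxolan-3-yl)methyl hexanoate (ozonide, not isolated) | CCCCCC(=O)OCC1OCOO1 | intermediate
8 | 2-oxoethyl hexanoate | CCCCCC(=O)OCC=O | intermediate
9 | 3,5-bis(benzyloxy)-6-methylidenecyclohexa-2,4-dien-1-one (ortho-quinone methide, not isolated) | C=C1C(=O)C=C(OCc2ccccc2)C=C1OCc1ccccc1 | intermediate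
10 | (E)-2-{(2R)-2-[diphenyl(trimethylsilyloxy)methyl]pyrrolidin-1-yl}ethenyl hexanoate (enamine, not isolated) | CCCCCC(=O)O/C=C/N1CCC[C@@H]1C(c1ccccc1)(c1ccccc1)O[Si](C)(C)C | intermediate
11 | (2S)-3-[2,4-bis(benzyloxy)-6-hydroxyphenyl]-1-oxopropan-2-yl hexanoate (open-chain form, not isolated) | CCCCCC(=O)O[C@@H](Cc1c(O)cc(OCc2ccccc2)cc1OCc1ccccc1)C=O | intermediate
12 | (3S)-5,7-bis(benzyloxy)-2-hydroxychroman-3-yl hexanoate, anomeric mixture at C2 | CCCCCC(=O)O[C@H]1Cc2c(OCc3ccccc3)cc(OCc3ccccc3)cc2OC1O | intermediate
13 | (3S)-2-acetoxy-5,7-bis(benzyloxy)chroman-3-yl hexanoate, anomeric mixture at C2 | CCCCCC(=O)O[C@H]1Cc2c(OCc3ccccc3)cc(OCc3ccccc3)cc2OC1OC(C)=O | intermediate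
14 | diphenylzinc | c1ccc([Zn]c2ccccc2)cc1 | starting material
15 | (3S)-5,7-bis(benzyloxy)-2-bromochroman-3-yl hexanoate, anomeric mixture (not isolated) | CCCCCC(=O)O[C@H]1Cc2c(OCc3ccccc3)cc(OCc3ccccc3)cc2OC1Br | intermediate
16 | cis-fused 2-pentyl-1,3-dioxolan-2-ylium ion bridging O–C2 and O–C3 of the 5,7-bis(benzyloxy)chroman, C3 as in 12 (not isolated) | CCCCCC1=[O+][C@H]2Cc3c(OCc4ccccc4)cc(OCc4ccccc4)cc3O[C@H]2O1 | intermediate
17 | (2R,3S)-5,7-bis(benzyloxy)-2-phenylchroman-3-yl hexanoate | CCCCCC(=O)O[C@H]1Cc2c(OCc3ccccc3)cc(OCc3ccccc3)cc2O[C@@H]1c1ccccc1 | intermediate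
18 | C4 benzylic cation of 17 (not isolated) | CCCCCC(=O)O[C@H]1[CH+]c2c(OCc3ccccc3)cc(OCc3ccccc3)cc2O[C@@H]1c1ccccc1 | intermediate
19 | (2R,3S)-5,7-bis(benzyloxy)-4-hydroxy-2-phenylchroman-3-yl hexanoate, C4 epimers | CCCCCC(=O)O[C@H]1C(O)c2c(OCc3ccccc3)cc(OCc3ccccc3)cc2O[C@@H]1c1ccccc1 | intermediate
20 | (2R,3R)-5,7-bis(benzyloxy)-4-oxo-2-phenylchroman-3-yl hexanoate | CCCCCC(=O)O[C@H]1C(=O)c2c(OCc3ccccc3)cc(OCc3ccccc3)cc2O[C@@H]1c1ccccc1 | intermediate
21 | (2R,3R)-5,7-dihydroxy-4-oxo-2-phenylchroman-3-yl hexanoate | CCCCCC(=O)O[C@H]1C(=O)c2c(O)cc(O)cc2O[C@@H]1c1ccccc1 | target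

**Step count**

Total steps: 10. Longest linear sequence: 9 steps (steps 1, 2, 3, 5, 6, 7, 8, 9, 10); step 4 is a one-step side branch.

**Steps most likely to fail**

Step 5, which carries the label of a proposed new method.
- What may go wrong: the acyloxy-substituted enamine may form or react too slowly, so that the methide self-condenses on ring A or alkylates the catalyst nitrogen. Facial selectivity may be poor, and the hexanoate may migrate to the anomeric oxygen.
- Fallback (known chemistry, from sulfone 5, rejoining at flavan ester 17):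
  - K2CO3 releases methide 9 from 5 in the presence of (E)-styrylboronic acid, whose alkenyl group adds to the methide carbon (boronate conjugate addition to ortho-quinone methides). This should give 3,5-bis(benzyloxy)-2-[(2E)-3-phenylprop-2-en-1-yl]phenol F1.
  - Silylation with tert-butyldimethylsilyl chloride and imidazole gives tert-butyl{3,5-bis(benzyloxy)-2-[(2E)-3-phenylprop-2-en-1-yl]phenoxy}dimethylsilane F2.
  - Shi epoxidation with KHSO5 and the L-fructose-derived ketone (the enantiomer of the common D-fructose-derived catalyst) should give tert-butyl(3,5-bis(benzyloxy)-2-{[(2S,3S)-3-phenyloxiran-2-yl]methyl}phenoxy)dimethylsilane F3.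
  - Bu4NF frees 3,5-bis(benzyloxy)-2-{[(2S,3S)-3-phenyloxiran-2-yl]methyl}phenol F4.
  - Camphorsulfonic acid then drives 6-endo opening of the epoxide at the benzylic carbon with inversion, giving (2R,3S)-5,7-bis(benzyloxy)-2-phenylchroman-3-ol F5.
  - Hexanoyl chloride and pyridine give 17.
  - Here C3 is set by the epoxidation and C2 by the anti opening; compounds 12 and 13 and step 7 are bypassed.

Step 7.
- What may go wrong: phenyl may be delivered to the dioxolenium carbon instead of C2. Ring A of a second molecule may attack the C2 cation in a Friedel–Crafts sense, and trans selectivity may erode if the open oxocarbenium ion reacts.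
- Fallback (from acetate 13, rejoining at 17): the bromide 15 is made as before and coupled by a nickel-catalysed Negishi reaction with PhZnI·LiCl, NiCl2(dme) and 4,4′,4″-tri-tert-butyl-2,2′:6′,2″-terpyridine in N,N-dimethylacetamide at rt, as is known for glycosyl bromides. This path runs through a C2 radical and avoids the cation altogether; the phenyl group should enter trans to the C3 ester for steric reasons. It makes no new compound (F0).

Step 3.
- What may go wrong: the very electron-rich benzylic alcohol 4 may ionise and condense with ring A of a second molecule faster than the sulfinate captures it.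
- Fallback (from aldehyde 3, rejoining at sulfone 5, without the free benzylic alcohol):
  - Reductive amination of 3 with dimethylamine and NaBH(OAc)3 gives the Mannich base 3,5-bis(benzyloxy)-2-[(dimethylamino)methyl]phenol F6.
  - Methyl iodide gives [2,4-bis(benzyloxy)-6-hydroxyphenyl]methyl-trimethylammonium iodide F7.
  - Warming F7 with sodium p-toluenesulfinate in DMF expels trimethylamine, and the sulfinate adds at sulfur to the methide to give 5 (the known exchange of phenolic Mannich-base quaternary salts).

Further compounds
F1 | step 5 | 3,5-bis(benzyloxy)-2-[(2E)-3-phenylprop-2-en-1-yl]phenol | Oc1cc(OCc2ccccc2)cc(OCc2ccccc2)c1C/C=C/c1ccccc1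
F2 | step 5 | tert-butyl{3,5-bis(benzyloxy)-2-[(2E)-3-phenylprop-2-en-1-yl]phenoxy}dimethylsilane | CC(C)(C)[Si](C)(C)Oc1cc(OCc2ccccc2)cc(OCc2ccccc2)c1C/C=C/c1ccccc1
F3 | step 5 | tert-butyl(3,5-bis(benzyloxy)-2-{[(2S,3S)-3-phenyloxiran-2-yl]methyl}phenoxy)dimethylsilane | CC(C)(C)[Si](C)(C)Oc1cc(OCc2ccccc2)cc(OCc2ccccc2)c1C[C@@H]1O[C@H]1c1ccccc1
F4 | step 5 | 3,5-bis(benzyloxy)-2-{[(2S,3S)-3-phenyloxiran-2-yl]methyl}phenol | Oc1cc(OCc2ccccc2)cc(OCc2ccccc2)c1C[C@@H]1O[C@H]1c1ccccc1
F5 | step 5 | (2R,3S)-5,7-bis(benzyloxy)-2-phenylchroman-3-ol | O[C@H]1Cc2c(OCc3ccccc3)cc(OCc3ccccc3)cc2O[C@@H]1c1ccccc1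
F0 | step 7 | none | none
F6 | step 3 | 3,5-bis(benzyloxy)-2-[(dimethylamino)methyl]phenol | CN(C)Cc1c(O)cc(OCc2ccccc2)cc1OCc1ccccc1
F7 | step 3 | [2,4-bis(benzyloxy)-6-hydroxyphenyl]methyl-trimethylammonium iodide | C[N+](C)(C)Cc1c(O)cc(OCc2ccccc2)cc1OCc1ccccc1.[I-]
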